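**Analysis of the target**

Target 19 is a pentacycle. Numbering used throughout: pyrrole N-4, C-9a, C-1, C-2, C-3; azepane N-4, C-5 to C-9, C-9a; ring B C-9a, C-9, C-10, C-11, C-12, C-1; cis-fused γ-lactone C-11–O–C-14(=O)–C-13–C-12 with methyl C-15; ethyl C-16/C-17 on C-10; pendant γ-lactone C-18 to C-21 with methyl C-22 on C-3. The SMILES corresponds to 9R,10R,11S,12R,13R,18R,20S. Ring B carries four contiguous stereocentres: C-8, the lactone oxygen on C-11 and C-13 lie on one face, and the ethyl group lies on the other, trans to both of its neighbours. H-11, H-12 and H-13 are all cis, so the C-15 methyl sits on the concave face of the lactone (cis to C-1), which is the less stable C-13 epimer. In the pendant lactone the pyrrole (on C-18) and the methyl (on C-20) are trans. Sensitive groups are the electron-rich, fully substituted pyrrole (acids, oxidants), the C-18–O bond (a pyrrol-2-ylcarbinyl ester that ionises with acid) and the enolisable C-13 and C-20. The feature that the route exploits: N-4–C-9a=C-1 together with C-12 is a masked vinylogous amide, C-9a and C-12 being 1,3-related on ring B, so ring B is a cyclohexane-1,3-dione in disguise. The two cis hydrogens H-12/H-13 mark the C-12–C-13 bond as a hydrogenated butenolide double bond. The difficulty is to set the ring-B tetrad and the contra-thermodynamic methyl without strong acid or oxidant once the pyrrole exists.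

**Retrosynthetic reasoning**

19 to 17 (through 18): the acyl O–C-21 bond of the pendant lactone and the C-18–H bond are cut. The ionisable C-18–O bond is made last, under neutral conditions, and C-18 is set by a catalyst-controlled hydride transfer that does not depend on the remote ring-B centres.

17 to 15 and 16: the C-3–C-18 bond is cut. C-3 is the only free α-position of the pyrrole in 15, so acylation is regiochemically unambiguous, and 16 brings C-20 from the chiral pool.

15 to 14: H–C-12 and H–C-13 are removed (retro-hydrogenation). Both centres are then set together by syn delivery of hydrogen to the open face of a butenolide, which puts the methyl on the concave face without any enolate chemistry.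

14 to 11 and 12: the C-12=C-13 double bond (intramolecular olefination) and the O–C-14 ester bond are cut. This turns the lactone problem into a ketone at C-12 and a hydroxyl at C-11.

11 to 10: the C-11–O bond is cut. The forward reaction is an enolate hydroxylation anti to the C-10 ethyl group.

10 to 5 and 6 (key disconnection): C-1–C-2 and N-4–C-3 (pyrrole), N-4–C-9a (azepane) and C-1–C-9a (ring B) are cut in one operation. Ketone 10 is a vinylogous amide, so the three rings unravel to the open chain 5 plus the two-carbon unit 6, through 7, 8 and 9. The forward step must close three rings in sequence and relay C-10 to C-9 by equilibration.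

5 to 3 and 4: the C-8–C-9 bond is cut (malonate alkylation). The nitrogen arrives protected on a four-carbon chain.

3 to 1 and 2: the C-9–C-10 bond is cut (conjugate addition). This is the only step in which an external chiral catalyst sets a ring-B stereocentre (C-10).

**Alternatives that were turned down**

Alternative 1: the textbook Paal–Knorr cut of N-4–C-3 and N-4–C-9a. The amino 1,4-diketone A1 would condense to the pyrrole and the azepane at once. A1 must already carry every sp3 stereocentre of ring B and of both lactones. Its C-9, C-1 and C-18 are α to ketones; C-18 is an α-acyloxy ketone that epimerises and can eliminate carboxylate. The free primary amine can also open either lactone instead of forming a seven-membered imine. All the stereochemical work would be done before any ring-forming payoff, at roughly twice the step count.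

Alternative 2: a Diels–Alder reaction of a pyrrole-2,3-quinodimethane, forming C-9–C-10 and C-11–C-12. Enal A2 would be dearomatised by a secondary-amine catalyst to a trienamine and combined with 2 to give A3; the C-11 acetyl would then be turned into the C-11 oxygen by a retentive peracid oxidation. The amine-bound diene is strongly polarised, so the addition should be asynchronous (conjugate addition at C-10, then ring closure at C-12). Closure through a chair-like arrangement puts the C-11 acetyl trans to both neighbours, which makes ethyl and the C-12 chain cis, whereas the target needs the endo topology of A3. In addition, 2 is a weak electrophile for this activation mode and the peracid step would face an electron-rich pyrrole.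

Alternative 3: ring B from a dearomatised hydroquinone, because C-9a and C-11 are 1,4-related. Copper-catalysed enantioselective conjugate ethylation of the quinone monoketal A4 with allylation of the enolate would give A5 (C-9, C-10). A second conjugate addition at C-12, pyrrole annulation and ketal hydrolysis would lead to ketone A6, to be reduced and lactonised. The opening desymmetrisation is attractive. However, C-11 has to pass through ketone A6, in which C-10 and C-12 (between the carbonyl and the pyrrole) are both enolisable, and the preferred 2,6-cis arrangement places ethyl and the C-12 chain cis, opposite to the target. The C-9a ketone is also not a vinylogous amide, so the pyrrole needs extra carbon–carbon bond formation at C-1, and the route is three to four steps longer.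

Key step: step 3

Remark (assumption): the facial sense of the two catalyst-controlled steps (1 and 8) is assigned from the usual transition-state models, both catalysts being available in either (pseudo)enantiomeric form; 16 is taken as commercially available.

**Step 1**
Reactants: 1 dimethyl propanedioate (dimethyl malonate); 2 (3E)-hex-3-en-2-one
Product: 3 dimethyl 2-[(3S)-5-oxohexan-3-yl]propanedioate
Conditions: 9-amino(9-deoxy)epi-quinidine (20 mol %), PhCO2H (40 mol %), THF, 25 °C
Reagents that add atoms: none
Why: Organocatalytic Michael addition: the primary amine activates 2 as an iminium ion and the quinuclidine delivers the malonate; attack on the Si face of C-4 of 2 should set C-10 as (S) in 3 (this becomes 10R in the target by a change of CIP priorities only).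

**Step 2**
Reactants: 3 dimethyl 2-[(3S)-5-oxohexan-3-yl]propanedioate; 4 tert-butyl N-(4-bromobutyl)carbamate
Product: 5 dimethyl 2-{4-[(tert-butoxycarbonyl)amino]butyl}-2-[(3S)-5-oxohexan-3-yl]propanedioate
Conditions: NaH (1.05 equiv), DMF, 0 °C; then 4, NaI (10 mol %), 45 °C
Reagents that add atoms: none
Why: Malonate alkylation (SN2): one equivalent of base deprotonates only the malonate C–H, so the ketone does not enolise and C-10 is untouched; the new quaternary carbon (future C-9) is not stereogenic.

**Step 3**
Reactants: 5 dimethyl 2-{4-[(tert-butoxycarbonyl)amino]butyl}-2-[(3S)-5-oxohexan-3-yl]propanedioate; 6 chloroacetaldehyde (50 % in water)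
Product: 10 (7aR,8S)-8-ethyl-4,5,6,7,7a,8,9,10-octahydroazepino[3,2,1-hi]indol-10-one, via cyclic keto ester 7 (not isolated), via amino dione 8 (not isolated), via bicyclic enaminone 9 (not isolated)
Conditions: KOtBu (3 equiv), THF, 0 °C; then 6 M aq. HCl, 80 °C; then NaOAc to pH 5–6 and 6 (1.5 equiv), 55 °C; one pot
Reagents that add atoms: none
Why: KOtBu forms the methyl-ketone enolate (C-1), which attacks one of the two ester groups in a Claisen (Dieckmann-type) condensation, a 6-(enolexo)-exo-trig closure of ring B that deprotonation of the resulting 1,3-dione 7 makes irreversible. Hot aqueous HCl should then hydrolyse and decarboxylate the remaining β-keto ester, remove the Boc group and, through the enol, equilibrate the new stereocentre C-9 to the trans (9R,10S) arrangement of 8, so that both C-9 epimers converge and C-10 from step 1 is the only control element. At pH 5–6 the liberated amine condenses with the carbonyl at C-9a (7-exo-trig addition, then loss of water); the other carbonyl would require a nine-membered ring, which secures the regiochemistry and gives the vinylogous amide 9 (azepane ring). Chloroacetaldehyde 6 then joins C-1 and N-4 of 9 in a Hantzsch-type annulation (aldol-type attack of the enaminone carbon, 5-exo-tet N-alkylation, dehydration) that closes the pyrrole; C-2 and C-3 are both CH, so either orientation of 6 leads to 10, and aromatisation drives the sequence. The closest known reaction types are the one-pot Claisen–decarboxylation route to cyclohexane-1,3-diones and the synthesis of 4-oxotetrahydroindoles from cyclic enaminones and α-halo aldehydes. The step needs selectivity between the two ketone enolates of 5 (only the methyl enolate reaches an ester through a six-membered ring) and mutual tolerance of the stages, which the strictly sequential change of pH should provide.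

**Step 4**
Reactants: 10 (7aR,8S)-8-ethyl-4,5,6,7,7a,8,9,10-octahydroazepino[3,2,1-hi]indol-10-one
Product: 11 (7aR,8R,9S)-8-ethyl-9-hydroxy-4,5,6,7,7a,8,9,10-octahydroazepino[3,2,1-hi]indol-10-one
Conditions: KN(SiMe3)2 (1.1 equiv), THF, −78 °C; 3-phenyl-2-(phenylsulfonyl)oxaziridine (1.2 equiv); AcOH quench
Reagents that add atoms: 3-phenyl-2-(phenylsulfonyl)oxaziridine, O=S(=O)(N1OC1c1ccccc1)c1ccccc1
Why: Enolate hydroxylation: C-11 is the only α-methylene of the C-12 ketone, and the oxaziridine should approach anti to the adjacent C-10 ethyl group, giving the 10,11-trans (11S) ketol, which is also the epimer favoured on equilibration.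

**Step 5**
Reactants: 11 (7aR,8R,9S)-8-ethyl-9-hydroxy-4,5,6,7,7a,8,9,10-octahydroazepino[3,2,1-hi]indol-10-one; 12 2-(diethoxyphosphoryl)propanoic acid
Product: 14 tetracyclic butenolide (9R,10R,11S; C-12=C-13; C-3 unsubstituted), via phosphonate ester 13 (not isolated)
Conditions: DCC (1.2 equiv), DMAP (10 mol %), CH2Cl2, 0 → 25 °C; filtration; then LiCl (2 equiv), DBU (1.5 equiv), MeCN, 25 → 60 °C
Reagents that add atoms: none
Why: Steglich esterification followed by an intramolecular Horner–Wadsworth–Emmons olefination of the C-12 ketone (5-exo-trig addition, then loss of diethyl phosphate) should close the butenolide; C-11 keeps its configuration and C-12/C-13 become a tetrasubstituted alkene.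

**Step 6**
Reactants: 14 tetracyclic butenolide (9R,10R,11S; C-12=C-13; C-3 unsubstituted)
Product: 15 tetracyclic lactone (9R,10R,11S,12R,13R; C-3 unsubstituted)
Conditions: H2 (4 bar), 10 % Pd/C, EtOAc, 25 °C
Reagents that add atoms: none
Why: Heterogeneous catalytic hydrogenation: both hydrogens should add syn to the face of the butenolide that carries only H-11, the other face being covered by C-10 of ring B; this sets C-12 (R) and C-13 (R) together, gives the cis ring fusion and leaves the methyl on the concave face.

**Step 7**
Reactants: 15 tetracyclic lactone (9R,10R,11S,12R,13R; C-3 unsubstituted); 16 (3S)-3-methyloxolane-2,5-dione ((S)-methylsuccinic anhydride)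
Product: 17 (2S)-2-methyl-4-oxo-4-(C-3 of lactone 15)butanoic acid
Conditions: AlCl3 (2.5 equiv), 16 (1.2 equiv), CH2Cl2–MeNO2, −20 → 0 °C; aqueous work-up at pH 3
Reagents that add atoms: none
Why: Friedel–Crafts acylation at the only free α-position (C-3) of the pyrrole; attack at the less hindered anhydride carbonyl (remote from the methyl) should place the untouched stereocentre of 16 as C-20 (S) and leave a free acid at C-21.

**Step 8**
Reactants: 17 (2S)-2-methyl-4-oxo-4-(C-3 of lactone 15)butanoic acid
Product: 19 CNP0232452.4 (9R,10R,11S,12R,13R,18R,20S), via hydroxy acid 18 (not isolated)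
Conditions: RuCl[(R,R)-TsDPEN](p-cymene) (2 mol %), HCO2Na (5 equiv), H2O–MeOH, 40 °C; extraction at pH 5; then DIC (1.2 equiv), DMAP (10 mol %), CH2Cl2, 0 °C
Reagents that add atoms: none
Why: Noyori-type asymmetric transfer hydrogenation of the aryl ketone under neutral formate conditions should set C-18 (R) by catalyst control; carbodiimide lactonisation then acylates the carbinol oxygen without breaking the C-18–O bond, so the trans (18R,20S) lactone forms with retention and without acid.

**Compound list**

1 | dimethyl propanedioate (dimethyl malonate) | COC(=O)CC(=O)OC | starting material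
2 | (3E)-hex-3-en-2-one | CC/C=C/C(C)=O | starting material
3 | dimethyl 2-[(3S)-5-oxohexan-3-yl]propanedioate | CC[C@H](C(C(=O)OC)C(=O)OC)CC(C)=O | intermediate
4 | tert-butyl N-(4-bromobutyl)carbamate | CC(C)(C)OC(=O)NCCCCBr | starting material
5 | dimethyl 2-{4-[(tert-butoxycarbonyl)amino]butyl}-2-[(3S)-5-oxohexan-3-yl]propanedioate | CC[C@H](C(CCCCNC(=O)OC(C)(C)C)(C(=O)OC)C(=O)OC)CC(C)=O | intermediate
6 | chloroacetaldehyde | ClCC=O | starting material
7 | methyl (6S)-1-{4-[(tert-butoxycarbonyl)amino]butyl}-6-ethyl-2,4-dioxocyclohexane-1-carboxylate (both C-1 epimers; potassium enolate in the flask) | CC[C@H]1CC(=O)CC(=O)C1(CCCCNC(=O)OC(C)(C)C)C(=O)OC | intermediate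
8 | (4R,5S)-4-(4-aminobutyl)-5-ethylcyclohexane-1,3-dione (hydrochloride in the flask) | CC[C@H]1CC(=O)CC(=O)[C@@H]1CCCCN | intermediate
9 | (5aR,6S)-6-ethyl-1,2,3,4,5,5a,6,7-octahydro-8H-1-benzazepin-8-one | CC[C@H]1CC(=O)C=C2NCCCC[C@H]12 | intermediate
10 | (7aR,8S)-8-ethyl-4,5,6,7,7a,8,9,10-octahydroazepino[3,2,1-hi]indol-10-one | CC[C@H]1CC(=O)c2ccn3c2[C@@H]1CCCC3 | intermediate
11 | (7aR,8R,9S)-8-ethyl-9-hydroxy-4,5,6,7,7a,8,9,10-octahydroazepino[3,2,1-hi]indol-10-one | CC[C@H]1[C@H](O)C(=O)c2ccn3c2[C@@H]1CCCC3 | intermediate
12 | 2-(diethoxyphosphoryl)propanoic acid (racemic) | CCOP(=O)(OCC)C(C)C(=O)O | starting material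
13 | (7aR,8R,9S)-8-ethyl-10-oxo-4,5,6,7,7a,8,9,10-octahydroazepino[3,2,1-hi]indol-9-yl 2-(diethoxyphosphoryl)propanoate | CC[C@H]1[C@H](OC(=O)C(C)P(=O)(OCC)OCC)C(=O)c2ccn3c2[C@@H]1CCCC3 | intermediate
14 | tetracyclic butenolide: skeleton of 19 without the C-3 lactone and with a C-12=C-13 double bond (9R,10R,11S) | CC[C@H]1[C@@H]2OC(=O)C(C)=C2c2ccn3c2[C@@H]1CCCC3 | intermediate
15 | tetracyclic lactone: skeleton of 19 without the C-3 lactone (9R,10R,11S,12R,13R) | CC[C@H]1[C@@H]2OC(=O)[C@H](C)[C@@H]2c2ccn3c2[C@@H]1CCCC3 | intermediate
16 | (3S)-3-methyloxolane-2,5-dione ((S)-methylsuccinic anhydride) | C[C@H]1CC(=O)OC1=O | starting material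
17 | (2S)-2-methyl-4-oxo-4-(C-3 of 15)butanoic acid (9R,10R,11S,12R,13R,20S) | CC[C@H]1[C@@H]2OC(=O)[C@H](C)[C@@H]2c2cc(C(=O)C[C@H](C)C(=O)O)n3c2[C@@H]1CCCC3 | intermediate
18 | (2S,4R)-4-hydroxy-2-methyl-4-(C-3 of 15)butanoic acid (9R,10R,11S,12R,13R,18R,20S) | CC[C@H]1[C@@H]2OC(=O)[C@H](C)[C@@H]2c2cc([C@H](O)C[C@H](C)C(=O)O)n3c2[C@@H]1CCCC3 | intermediate
19 | CNP0232452.4 (9R,10R,11S,12R,13R,18R,20S) | CC[C@H]1[C@@H]2OC(=O)[C@H](C)[C@@H]2c2cc([C@H]3C[C@H](C)C(=O)O3)n3c2[C@@H]1CCCC3 | target

**Step count and least certain steps**

Total step count: 8. Longest linear sequence: 8 (from 1 and 2).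

Step 3 (key step). The stage most likely to fail is the last one: in the crude buffered aqueous mixture, 6 may hydrate or oligomerise faster than it is captured, and closure through oxygen instead of nitrogen may compete on the ring-constrained vinylogous amide. A second concern is partial loss of C-10 integrity by retro-Michael fragmentation while the ketone enolates are present, and incomplete equilibration at C-9. Fallback: the cascade is stopped after the acid stage and 9 is isolated from 5. Compound 9 is N-alkylated with 2-bromo-1,1-diethoxyethane (NaH, NaI, DMF, 80 °C) to the N-(2,2-diethoxyethyl) vinylogous amide F1. Aqueous CF3CO2H then unmasks the aldehyde, C-1 attacks the oxocarbenium ion and dehydration returns the route at 10.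

Step 1. A small aliphatic β-substituent gives weak facial discrimination in the iminium ion, and iminium formation from an aliphatic enone is slow, so the enantiomeric purity of C-10 is at risk. Fallback with the roles reversed: from 1, Knoevenagel condensation with propanal gives dimethyl 2-propylidenepropanedioate F2. Enamine activation of acetone by a chiral primary amine–thiourea adds it to F2 and returns the route at 3.

Step 5. The C-12 carbonyl is a vinylogous amide and therefore a poor electrophile, so the olefination may stall while base epimerises C-11 through the ketol or the butenolide dienolate. Fallback from 11: acylation with 2-bromopropanoyl bromide (pyridine) gives the bromo ester F3. A zinc-mediated intramolecular Reformatsky addition closes the β-hydroxy lactone F4, and dehydration of its tertiary pyrrolylcarbinol (MsCl, Et3N) returns the route at 14.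

Step 6. The double bond is tetrasubstituted and conjugated with a donor, so hydrogen uptake may be slow, and hydrogenolysis of the allylic C-11–O bond may compete. Fallback from 14: copper hydride conjugate reduction (Cu(OAc)2, 1,2-bis(diphenylphosphino)benzene, diethoxy(methyl)silane) delivers hydride to C-12 from the open face and gives the silyl ketene acetal F5. Kinetic protonation (AcOH, THF, −78 °C) from the same convex face returns the route at 15.

Step 7. The anhydride may open at the carbonyl next to the methyl group, and AlCl3 may oligomerise the electron-rich pyrrole. Fallback from 15: acylation with the regiochemically defined acid chloride methyl (2S)-4-chloro-2-methyl-4-oxobutanoate F6 (from the corresponding half ester) under Et2AlCl gives the keto ester F7. Transfer hydrogenation as in step 8 gives the hydroxy ester F8, which lactonises on warming with catalytic 2-hydroxypyridine and returns the route at 19.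

Step 8. Hydride transfer to the electron-rich, ortho-substituted acylpyrrole may be slow, and the pyrrol-2-ylcarbinol may ionise, which would erode C-18 or lead to over-reduction. Fallback from 17: unselective reduction (NaBH4, CeCl3, MeOH) gives 18 together with its C-18 epimer F9. Lactonisation with DIC gives 19 and the cis-lactone F10, which are separated. F10 is recycled by mild saponification to F9 and MnO2 oxidation of the activated carbinol back to 17.

**Further compounds**

F1 | step 3 | (5aR,6S)-1-(2,2-diethoxyethyl)-6-ethyl-1,2,3,4,5,5a,6,7-octahydro-8H-1-benzazepin-8-one | CC[C@H]1CC(=O)C=C2N(CC(OCC)OCC)CCCC[C@H]12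
F2 | step 1 | dimethyl 2-propylidenepropanedioate | CCC=C(C(=O)OC)C(=O)OC
F3 | step 5 | 2-bromopropanoate ester of 11 (7aR,8R,9S) | CC[C@H]1[C@H](OC(=O)C(C)Br)C(=O)c2ccn3c2[C@@H]1CCCC3
F4 | step 5 | β-hydroxy lactone: 12-hydroxy derivative of 15 (9R,10R,11S; C-12 and C-13 unassigned) | CC[C@H]1[C@@H]2OC(=O)C(C)C2(O)c2ccn3c2[C@@H]1CCCC3
F5 | step 6 | diethoxy(methyl)silyl ketene acetal of 15 (9R,10R,11S,12S) | CC[C@H]1[C@@H]2OC(O[Si](C)(OCC)OCC)=C(C)[C@@H]2c2ccn3c2[C@@H]1CCCC3
F6 | step 7 | methyl (2S)-4-chloro-2-methyl-4-oxobutanoate | ClC(=O)C[C@H](C)C(=O)OC
F7 | step 7 | methyl ester of 17 | CC[C@H]1[C@@H]2OC(=O)[C@H](C)[C@@H]2c2cc(C(=O)C[C@H](C)C(=O)OC)n3c2[C@@H]1CCCC3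
F8 | step 7 | methyl ester of 18 (18R,20S) | CC[C@H]1[C@@H]2OC(=O)[C@H](C)[C@@H]2c2cc([C@H](O)C[C@H](C)C(=O)OC)n3c2[C@@H]1CCCC3
F9 | step 8 | C-18 epimer of 18 (18S,20S) | CC[C@H]1[C@@H]2OC(=O)[C@H](C)[C@@H]2c2cc([C@@H](O)C[C@H](C)C(=O)O)n3c2[C@@H]1CCCC3
F10 | step 8 | C-18 epimer of 19 (cis pendant lactone; 18S,20S) | CC[C@H]1[C@@H]2OC(=O)[C@H](C)[C@@H]2c2cc([C@@H]3C[C@H](C)C(=O)O3)n3c2[C@@H]1CCCC3
A1 | alternative 1 | amino 1,4-diketone for a Paal–Knorr closure (C-9a ketone; C-3 ketone; 4-aminobutyl on C-9; both lactones in place) | CC[C@H]1[C@@H]2OC(=O)[C@H](C)[C@@H]2C(CC(=O)[C@H]3C[C@H](C)C(=O)O3)C(=O)[C@@H]1CCCCN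
A2 | alternative 2 | (2E)-3-(6,7,8,9-tetrahydro-5H-pyrrolo[1,2-a]azepin-1-yl)prop-2-enal | O=C/C=C/c1ccn2CCCCCc12
A3 | alternative 2 | endo cycloadduct required: 11-acetyl-10-ethyl tricycle with a 2-oxoethyl group on C-12 | CC[C@H]1[C@H](C(C)=O)[C@H](CC=O)c2ccn3c2[C@@H]1CCCC3
A4 | alternative 3 | 4,4-dimethoxycyclohexa-2,5-dien-1-one | COC1(OC)C=CC(=O)C=C1
A5 | alternative 3 | trans-2-allyl-3-ethyl-4,4-dimethoxycyclohex-5-en-1-one (configured as C-9 and C-10 of 19) | CC[C@@H]1[C@@H](CC=C)C(=O)C=CC1(OC)OC
A6 | alternative 3 | C-11 ketone: methyl 2-(10-ethyl-11-oxo tricycle-12-yl)propanoate | CC[C@H]1C(=O)[C@H](C(C)C(=O)OC)c2ccn3c2[C@@H]1CCCC3
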